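**Strategy**

Everything rests on opening lactone ring A of the 6,7-dimethoxycoumarin half (ring atoms O1, C2, C3, C4, C4a, C8a; fused benzene ring B) at C4–C4a and O1–C2. Because C4a is ortho to the oxygen-bearing C8a and para to the methoxy-bearing C7, it maps onto C6 of 3,4-dimethoxyphenol, the site that phenol offers most readily to an electrophile. A single acid-mediated Pechmann-type [3+3] annulation therefore makes both bonds and closes ring A. Its three-carbon partner is a 3-(dimethylamino)acrylate (a masked formylacetate) whose C2 already bears the umbelliferone oxygen, so the C3–O aryl ether is installed earlier by simple alkylation of umbelliferone.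

Key step: step 3

Remark: the enamino ester is drawn as its (Z) isomer (amino group trans to the ester), the geometry such push–pull enamines normally adopt; the double bond is consumed in the annulation, so this assignment does not affect the outcome.

**Route**

Step 1
Reactants: 1 umbelliferone (7-hydroxy-2H-chromen-2-one); 2 ethyl bromoacetate
Product: 3 ethyl 2-[(2-oxo-2H-chromen-7-yl)oxy]acetate
Conditions: K2CO3, acetone, reflux
Reagents that add atoms: none
Why: Williamson ether synthesis, in which the acidic 7-hydroxyl is deprotonated by carbonate and the phenoxide displaces bromide from the primary alpha-bromo ester by SN2, while dry carbonate in acetone is too mild to open the lactone.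

Step 2
Reactants: 3 ethyl 2-[(2-oxo-2H-chromen-7-yl)oxy]acetate; 4 tert-butoxybis(dimethylamino)methane (Bredereck's reagent)
Product: 6 ethyl (2Z)-3-(dimethylamino)-2-[(2-oxo-2H-chromen-7-yl)oxy]prop-2-enoate, via aminal adduct 5 (not isolated)
Conditions: 4 (1.5 equiv), PhMe, 100 °C, N2; volatiles removed in vacuo
Reagents that add atoms: none
Why: Bredereck aminomethylenation of an active methylene, in which tert-butoxide released on ionisation of 4 deprotonates the aryloxyacetate alpha-carbon, the enolate adds to the tetramethylformamidinium ion to give aminal 5, and loss of dimethylamine gives the push–pull enamine, all under anhydrous, non-hydrolytic conditions that should leave the lactone closed.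

Step 3
Reactants: 6 ethyl (2Z)-3-(dimethylamino)-2-[(2-oxo-2H-chromen-7-yl)oxy]prop-2-enoate; 7 3,4-dimethoxyphenol
Product: 10 daphnoretin methyl ether (6,7-dimethoxy-3-[(2-oxo-2H-chromen-7-yl)oxy]-2H-chromen-2-one), via Friedel–Crafts adduct 8 (not isolated), via hydroxycinnamate 9 (not isolated)
Conditions: 7 (1.3 equiv), MsOH, 0 °C to rt, 6 added to 7; ice water; recrystallisation
Reagents that add atoms: none
Why: In MsOH the push–pull enamine 6 is protonated at C2, the carbon bearing the aryloxy group, giving an N,N-dimethyliminium ion whose carbon (the future C4) is attacked by C6 of phenol 7 to give adduct 8; the benzylic dimethylammonium group then leaves through a cation stabilised by the para methoxy group to give hydroxycinnamate 9, whose phenol oxygen displaces ethanol from the ester. The closest known reaction type is the Pechmann condensation of phenols with formylacetate esters, including the acid-mediated variant in which 2-heteroatom-substituted 3-(dimethylamino)propenoates and electron-rich phenols give 3-substituted coumarins. Ring A is closed after the intermolecular C4–C4a bond formation by a 6-exo-trig acyl substitution that forms O1–C2. No stereocentre remains: the two stereocentres of 8 vanish on elimination, and the alkene geometry of 9 is not limiting, because reversible protonation at the ester alpha-carbon interconverts the isomers and only the one with aryl and ester cis can lactonise. Two selectivities are needed: attack through C6 of 7 (para to the 3-methoxy group, ortho to the hydroxyl, unhindered) and not through C2, which is flanked by two oxygen-bearing carbons, and intermolecular capture of the iminium ion by 7 in preference to cyclisation onto C6 or C8 of the umbelliferone ring, which the lactone carbonyl deactivates and which 7, with three oxygen donors and used in slight excess, should outrun. The existing lactone, the methyl ethers and the new enol-type aryl ether should be inert to anhydrous MsOH at room temperature.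

**Compound list**

1 | umbelliferone (7-hydroxy-2H-chromen-2-one) | O=c1ccc2ccc(O)cc2o1 | starting material
2 | ethyl bromoacetate | CCOC(=O)CBr | starting material
3 | ethyl 2-[(2-oxo-2H-chromen-7-yl)oxy]acetate | CCOC(=O)COc1ccc2ccc(=O)oc2c1 | intermediate
4 | tert-butoxybis(dimethylamino)methane (Bredereck's reagent) | CN(C)C(OC(C)(C)C)N(C)C | starting material
5 | ethyl 3,3-bis(dimethylamino)-2-[(2-oxo-2H-chromen-7-yl)oxy]propanoate (racemic aminal, not isolated) | CCOC(=O)C(Oc1ccc2ccc(=O)oc2c1)C(N(C)C)N(C)C | intermediate
6 | ethyl (2Z)-3-(dimethylamino)-2-[(2-oxo-2H-chromen-7-yl)oxy]prop-2-enoate | CCOC(=O)/C(=C/N(C)C)Oc1ccc2ccc(=O)oc2c1 | intermediate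
7 | 3,4-dimethoxyphenol | COc1ccc(O)cc1OC | starting material
8 | ethyl 3-(dimethylamino)-3-(2-hydroxy-4,5-dimethoxyphenyl)-2-[(2-oxo-2H-chromen-7-yl)oxy]propanoate (mixture of racemic diastereomers, not isolated) | CCOC(=O)C(Oc1ccc2ccc(=O)oc2c1)C(N(C)C)c1cc(OC)c(OC)cc1O | intermediate
9 | ethyl (2E)-3-(2-hydroxy-4,5-dimethoxyphenyl)-2-[(2-oxo-2H-chromen-7-yl)oxy]prop-2-enoate (aryl cis to ester, not isolated) | CCOC(=O)/C(Oc1ccc2ccc(=O)oc2c1)=C\c1cc(OC)c(OC)cc1O | intermediate
10 | daphnoretin methyl ether (6,7-dimethoxy-3-[(2-oxo-2H-chromen-7-yl)oxy]-2H-chromen-2-one; no stereocentres) | COc1cc2cc(Oc3ccc4ccc(=O)oc4c3)c(=O)oc2cc1OC | target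

**Step count**

Total steps: 3. Longest linear sequence: 3 steps (1 to 3 to 6 to 10).

**Steps most likely to fail**

1. Step 3 (key annulation). The iminium ion may cyclise onto the umbelliferone ring of its own aryloxy group (furan closure) instead of being captured by the phenol. The benzylic cation may also be trapped by a second phenol molecule before elimination and lactonisation. Fallback: a Perkin–Oglialoro construction of ring A through C3–C4 and O1–C2, setting out from 3. Ester 3 is hydrolysed under acidic conditions (aqueous HCl, dioxane, reflux), which keep the lactone closed, to [(2-oxo-2H-chromen-7-yl)oxy]acetic acid F1. F1 is then heated with commercial 2-hydroxy-4,5-dimethoxybenzaldehyde (COc1cc(C=O)c(O)cc1OC) in Ac2O with Et3N at about 120 °C. O-acylation of the salicylaldehyde by the mixed anhydride, intramolecular aldol-type condensation and dehydration should give the 3-aryloxycoumarin, so the fallback comes back to the route at 10.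

2. Step 2 (aminomethylenation). The condensation may stall because the aryloxyacetate is only weakly C–H acidic, or the liberated dimethylamine and tert-butoxide may attack the lactone on prolonged heating. Fallback: a Claisen formylation, setting out from 3. Treatment with NaH and ethyl formate in THF (0 °C to rt), then dilute acid, should give ethyl 3-oxo-2-[(2-oxo-2H-chromen-7-yl)oxy]propanoate F2, which exists largely as its enol; any alkoxide opening of the lactone is reversed on acidification. Condensation of F2 with dimethylamine (Me2NH·HCl, NaOAc, EtOH, rt) with loss of water returns to the route at 6.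

3. Step 1 (O-alkylation). Adventitious hydroxide may open the lactone or saponify the bromo ester, leaving the alkylation incomplete. Fallback: a base-free Mitsunobu etherification, setting out from 1. Umbelliferone is coupled with ethyl glycolate (OCC(=O)OCC) using PPh3 and diisopropyl azodicarboxylate in THF (0 °C to rt), activating the alcohol partner instead of displacing a halide, and comes back to the route directly at 3.

**Further compounds**

F1 | step 3 | [(2-oxo-2H-chromen-7-yl)oxy]acetic acid | OC(=O)COc1ccc2ccc(=O)oc2c1
F2 | step 2 | ethyl 3-oxo-2-[(2-oxo-2H-chromen-7-yl)oxy]propanoate (racemic, enolisable; drawn as the aldehyde tautomer) | CCOC(=O)C(C=O)Oc1ccc2ccc(=O)oc2c1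
F0 | step 1 | none | none
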